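**Strategy.** The chain is numbered C1 (guaiacyl end) to C7. The C2–C6 segment, oxygenated at C3, C5 and C6, is taken from a furan: C2–C5 are the four furan carbons and C6 is the attached carbinol. Oxidative ring expansion of (S)-2-[4-(benzyloxy)phenyl]-1-(furan-2-yl)ethanol turns the aromatic ring in one operation into a 2H-pyran-3(6H)-one (ring O–C2–C3=C4–C5(=O)–C6). This ring carries the C5 carbonyl, a C3=C4 enone for placing the C3 oxygen, and C2 as a lactol, a latent aldehyde. The ring then relays the C6 configuration to C3 and C5, and a Wittig reaction at C2 with an O-benzylvanillyl ylide adds C1 and the second arene.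

Key step: step 4

Assumption: 4-(benzyloxy)phenylacetic acid (1) and 4-(benzyloxy)-3-methoxybenzyl alcohol (16) are taken as catalogue compounds; they are the O-benzyl derivatives of 4-hydroxyphenylacetic acid and of vanillyl alcohol.

**Route**

Step 1
Reactants: 1 4-(benzyloxy)phenylacetic acid
Product: 3 2-[4-(benzyloxy)phenyl]-N-methoxy-N-methylacetamide, via acyl imidazolide 2 (not isolated)
Conditions: CDI, CH2Cl2, rt; then MeNH(OMe)·HCl, rt
Reagents that add atoms: N,O-dimethylhydroxylamine hydrochloride, CNOC.Cl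
Why: Weinreb amide formation by acyl-imidazolide activation and aminolysis, a standard amidation in which the aryl benzyl ether is inert.

Step 2
Reactants: 4 furan; 3 2-[4-(benzyloxy)phenyl]-N-methoxy-N-methylacetamide
Product: 6 2-[4-(benzyloxy)phenyl]-1-(furan-2-yl)ethan-1-one, via 2-furyllithium 5 (not isolated)
Conditions: furan, n-BuLi, THF, −78 → 0 °C; then 3, −78 → 0 °C; cold 1 M HCl
Reagents that add atoms: none
Why: α-Lithiation of furan followed by Weinreb ketone synthesis, in which the chelated tetrahedral adduct prevents over-addition and the low temperature favours addition over enolisation of the arylacetamide.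

Step 3
Reactants: 6 2-[4-(benzyloxy)phenyl]-1-(furan-2-yl)ethan-1-one
Product: 7 (S)-2-[4-(benzyloxy)phenyl]-1-(furan-2-yl)ethanol
Conditions: RuCl[(S,S)-TsDPEN](p-cymene) (1 mol %), HCO2H/Et3N (5:2), rt
Reagents that add atoms: none
Why: Noyori asymmetric transfer hydrogenation, in which the furyl ring takes the aryl role in the CH–π-organised transition state, so the (S,S) catalyst should deliver hydride to the face that gives the (S)-carbinol (sets C6).

Step 4
Reactants: 7 (S)-2-[4-(benzyloxy)phenyl]-1-(furan-2-yl)ethanol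
Product: 9 (2S)-2-[4-(benzyloxy)benzyl]-6-hydroxy-2H-pyran-3(6H)-one (mixture of anomers at the lactol carbon), via Z-4-oxo-enal 8 (not isolated)
Conditions: NBS (1.05 equiv), NaHCO3, NaOAc, THF/H2O (4:1), 0 °C
Reagents that add atoms: water, O
Why: This is an Achmatowicz rearrangement, a known reaction of furyl carbinols: NBS attacks the furan at its unsubstituted α-carbon (chain C2), water adds, and the resulting 2,5-dioxygenated dihydrofuran collapses to the Z-4-oxo-enal 8. The C6 hydroxyl then adds to the aldehyde carbon C2 in a 6-exo-trig hemiacetalisation, closing the ring O–C2–C3=C4–C5(=O)–C6. The only new stereocentre is the anomeric carbon C2, which forms as an equilibrating mixture and needs no control at this stage. The step needs chemoselectivity for the furan over the benzyloxyphenyl ring and retention at C6: furan is by far the more electron-rich π system toward one equivalent of NBS at 0 °C, the O-benzyl group keeps the phenol from being oxidised, no bond to C6 is broken, and the bicarbonate/acetate buffer keeps the newly α-keto C6–H from enolising.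

Step 5
Reactants: 9 (2S)-2-[4-(benzyloxy)benzyl]-6-hydroxy-2H-pyran-3(6H)-one
Product: 10 (2S,6S)-2-[4-(benzyloxy)benzyl]-6-[(tert-butyldimethylsilyl)oxy]-2H-pyran-3(6H)-one (2,6-trans)
Conditions: TBSCl, imidazole, CH2Cl2, −78 → 0 °C; minor cis anomer removed by chromatography
Reagents that add atoms: tert-butyldimethylsilyl chloride, CC(C)(C)[Si](C)(C)Cl
Why: O-Silylation of the mutarotating lactol, in which the anomer with a pseudo-axial oxygen trans to the equatorial C6 side chain is favoured by the anomeric effect and should predominate (sets the temporary C2 centre used for face control).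

Step 6
Reactants: 10 (2S,6S)-2-[4-(benzyloxy)benzyl]-6-[(tert-butyldimethylsilyl)oxy]-2H-pyran-3(6H)-one
Product: 11 (1R,2S,4S,6S)-4-[4-(benzyloxy)benzyl]-2-[(tert-butyldimethylsilyl)oxy]-3,7-dioxabicyclo[4.1.0]heptan-5-one (oxirane cis to the side chain and trans to OTBS)
Conditions: 30% H2O2, NaOH (cat.), MeOH/THF, −10 → 0 °C
Reagents that add atoms: hydrogen peroxide, OO
Why: Weitz–Scheffer nucleophilic epoxidation, in which hydroperoxide adds to C3 on the face opposite the pseudo-axial anomeric silyloxy group and the enolate closes onto O–O, so the oxirane (C3 and C4) should lie cis to the C6 side chain; the 2,6-trans arrangement is also the thermodynamically preferred one, which guards C6 against base-mediated epimerisation.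

Step 7
Reactants: 11 the epoxy ketone
Product: 12 (2S,5R,6S)-2-[4-(benzyloxy)benzyl]-6-[(tert-butyldimethylsilyl)oxy]-5-hydroxyoxan-3-one
Conditions: (PhSe)2, NaBH4, EtOH, rt; then AcOH and 11, 0 °C
Reagents that add atoms: none
Why: Organoselenium reductive opening of an α,β-epoxy ketone (Miyashita conditions), in which phenylselenide opens the oxirane at C4, α to the carbonyl, and a second selenide removes selenium to leave the enol, so the C3–O bond and its configuration are untouched and the buffered medium avoids β-elimination.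

Step 8
Reactants: 12 the β-hydroxy ketone
Product: 13 (2S,3S,5R,6S)-2-[4-(benzyloxy)benzyl]-6-[(tert-butyldimethylsilyl)oxy]oxane-3,5-diol (both hydroxyls cis to the side chain)
Conditions: L-Selectride (2.5 equiv), THF, −78 °C; AcOH quench
Reagents that add atoms: none
Why: Diastereoselective ketone reduction with a bulky trialkylborohydride: in the chair with equatorial C6 side chain and axial C2 and C3 oxygens, axial approach to C5 is blocked by the syn-axial C3 oxygen, so equatorial hydride delivery should give the axial C5 alcohol, cis to the C3 hydroxyl and to the side chain (sets C5).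

Step 9
Reactants: 13 the diol
Product: 14 (2S,3S,5R,6S)-3,5-bis(benzyloxy)-2-[4-(benzyloxy)benzyl]-6-[(tert-butyldimethylsilyl)oxy]oxane
Conditions: BnBr (excess), TBAI (cat.), then NaH, THF/DMF, 0 °C → rt
Reagents that add atoms: benzyl bromide, BrCc1ccccc1
Why: Williamson etherification of both secondary hydroxyls, with benzyl bromide present before the base so that O-alkylation outruns any shift of the anomeric silyl group; all benzyl groups leave together in the last step.

Step 10
Reactants: 14 the bis-benzyl ether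
Product: 15 (3R,5S,6S)-3,5-bis(benzyloxy)-6-[4-(benzyloxy)benzyl]oxan-2-ol (anomeric mixture)
Conditions: TBAF, AcOH, THF, 0 °C
Reagents that add atoms: none
Why: Fluoride-mediated cleavage of the anomeric silyl acetal, buffered with acetic acid so that the liberated 2-O-benzyl hemiacetal is not exposed to base.

Step 11
Reactants: 16 4-(benzyloxy)-3-methoxybenzyl alcohol
Product: 17 [4-(benzyloxy)-3-methoxybenzyl]triphenylphosphonium bromide
Conditions: PPh3·HBr, MeCN, reflux
Reagents that add atoms: triphenylphosphine hydrobromide, Br.c1ccc(cc1)P(c1ccccc1)c1ccccc1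
Why: Direct phosphonium salt formation from an electron-rich benzylic alcohol, in which protonation and ionisation give a benzylic bromide/cation that triphenylphosphine captures (nucleophilic substitution).

Step 12
Reactants: 17 the phosphonium bromide; 15 the lactol
Product: 19 (3R,5S,6S)-3,5-bis(benzyloxy)-1-[4-(benzyloxy)-3-methoxyphenyl]-7-[4-(benzyloxy)phenyl]hept-1-en-6-ol (E/Z mixture; chain numbering), via phosphorus ylide 18 (not isolated)
Conditions: 17 (3 equiv), n-BuLi (3 equiv), THF, −78 → 0 °C; then 15, 0 °C → rt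
Reagents that add atoms: none
Why: Wittig olefination of the hydroxy aldehyde in equilibrium with the lactol (one equivalent of ylide is spent deprotonating the lactol, hence the excess); the semi-stabilised ylide should give an E/Z mixture that converges in the next step, and the styrene formed cannot be re-attacked by the C6 alkoxide.

Step 13
Reactants: 19 the alkene
Product: 20 (3S,5S,6S)-1-(4-hydroxy-3-methoxyphenyl)-7-(4-hydroxyphenyl)heptane-3,5,6-triol (target)
Conditions: H2 (1 atm), 10% Pd/C, EtOAc, rt; then MeOH added, rt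
Reagents that add atoms: none
Why: Catalytic hydrogenation of the C1=C2 alkene and hydrogenolysis of the four O-benzyl groups over palladium in one operation; starting in ethyl acetate should saturate the alkene before the then no longer allylic C3–O bond sees prolonged hydrogenolysis conditions, and no stereocentre is touched.

**Compound list**

1 | 4-(benzyloxy)phenylacetic acid | OC(=O)Cc1ccc(OCc2ccccc2)cc1 | starting material
2 | 2-[4-(benzyloxy)phenyl]-1-(imidazol-1-yl)ethan-1-one | O=C(Cc1ccc(OCc2ccccc2)cc1)n1ccnc1 | intermediate (not isolated)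
3 | 2-[4-(benzyloxy)phenyl]-N-methoxy-N-methylacetamide | CON(C)C(=O)Cc1ccc(OCc2ccccc2)cc1 | intermediate
4 | furan | c1ccoc1 | starting material
5 | 2-furyllithium | [Li]c1ccco1 | intermediate (not isolated)
6 | 2-[4-(benzyloxy)phenyl]-1-(furan-2-yl)ethan-1-one | O=C(Cc1ccc(OCc2ccccc2)cc1)c1ccco1 | intermediate
7 | (S)-2-[4-(benzyloxy)phenyl]-1-(furan-2-yl)ethanol | c1coc(c1)[C@@H](O)Cc1ccc(OCc2ccccc2)cc1 | intermediate
8 | (2Z,5S)-6-[4-(benzyloxy)phenyl]-5-hydroxy-4-oxohex-2-enal | O=C/C=C\C(=O)[C@@H](O)Cc1ccc(OCc2ccccc2)cc1 | intermediate (not isolated)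
9 | (2S)-2-[4-(benzyloxy)benzyl]-6-hydroxy-2H-pyran-3(6H)-one, anomeric mixture | O=C1C=CC(O)O[C@H]1Cc1ccc(OCc2ccccc2)cc1 | intermediate
10 | (2S,6S)-2-[4-(benzyloxy)benzyl]-6-[(tert-butyldimethylsilyl)oxy]-2H-pyran-3(6H)-one | O=C1C=C[C@H](O[Si](C)(C)C(C)(C)C)O[C@H]1Cc1ccc(OCc2ccccc2)cc1 | intermediate
11 | (1R,2S,4S,6S)-4-[4-(benzyloxy)benzyl]-2-[(tert-butyldimethylsilyl)oxy]-3,7-dioxabicyclo[4.1.0]heptan-5-one | O=C1[C@H]2O[C@H]2[C@H](O[Si](C)(C)C(C)(C)C)O[C@H]1Cc1ccc(OCc2ccccc2)cc1 | intermediate
12 | (2S,5R,6S)-2-[4-(benzyloxy)benzyl]-6-[(tert-butyldimethylsilyl)oxy]-5-hydroxyoxan-3-one | O=C1C[C@@H](O)[C@H](O[Si](C)(C)C(C)(C)C)O[C@H]1Cc1ccc(OCc2ccccc2)cc1 | intermediate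
13 | (2S,3S,5R,6S)-2-[4-(benzyloxy)benzyl]-6-[(tert-butyldimethylsilyl)oxy]oxane-3,5-diol | O[C@H]1C[C@@H](O)[C@H](O[Si](C)(C)C(C)(C)C)O[C@H]1Cc1ccc(OCc2ccccc2)cc1 | intermediate
14 | (2S,3S,5R,6S)-3,5-bis(benzyloxy)-2-[4-(benzyloxy)benzyl]-6-[(tert-butyldimethylsilyl)oxy]oxane | C(c1ccccc1)O[C@H]1C[C@@H](OCc2ccccc2)[C@H](O[Si](C)(C)C(C)(C)C)O[C@H]1Cc1ccc(OCc2ccccc2)cc1 | intermediate
15 | (3R,5S,6S)-3,5-bis(benzyloxy)-6-[4-(benzyloxy)benzyl]oxan-2-ol, anomeric mixture | C(c1ccccc1)O[C@H]1C[C@@H](OCc2ccccc2)C(O)O[C@H]1Cc1ccc(OCc2ccccc2)cc1 | intermediate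
16 | 4-(benzyloxy)-3-methoxybenzyl alcohol | COc1cc(CO)ccc1OCc1ccccc1 | starting material
17 | [4-(benzyloxy)-3-methoxybenzyl]triphenylphosphonium bromide | COc1cc(C[P+](c2ccccc2)(c2ccccc2)c2ccccc2)ccc1OCc1ccccc1.[Br-] | intermediate
18 | [4-(benzyloxy)-3-methoxybenzylidene]triphenylphosphorane | COc1cc(C=P(c2ccccc2)(c2ccccc2)c2ccccc2)ccc1OCc1ccccc1 | intermediate (not isolated)
19 | (3R,5S,6S)-3,5-bis(benzyloxy)-1-[4-(benzyloxy)-3-methoxyphenyl]-7-[4-(benzyloxy)phenyl]hept-1-en-6-ol, E/Z mixture | COc1cc(C=C[C@H](OCc2ccccc2)C[C@H](OCc2ccccc2)[C@@H](O)Cc2ccc(OCc3ccccc3)cc2)ccc1OCc1ccccc1 | intermediate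
20 | (3S,5S,6S)-1-(4-hydroxy-3-methoxyphenyl)-7-(4-hydroxyphenyl)heptane-3,5,6-triol | COc1cc(CC[C@H](O)C[C@H](O)[C@@H](O)Cc2ccc(O)cc2)ccc1O | target

**Count and risks**

Total step count: 13. Longest linear sequence: 12 (steps 1–10, 12, 13); step 11 is the side branch.

Steps most likely to fail:

1. Step 8. Hydride may be delivered with poor facial discrimination, axial attack competing with equatorial attack, or the lithium alkoxide of the β-hydroxy ketone may eliminate before it is reduced. The fallback sets C5 before C3 and lets its hydroxyl direct the epoxidation; it sets out from 10 and comes back at 13, replacing steps 6–8. Luche reduction of 10 (NaBH4, CeCl3·7H2O, MeOH, −78 °C) should give the allylic alcohol with the hydroxyl trans to the side chain, (2S,3R,6S)-2-[4-(benzyloxy)benzyl]-6-[(tert-butyldimethylsilyl)oxy]-3,6-dihydro-2H-pyran-3-ol F1. Mitsunobu inversion (4-nitrobenzoic acid, PPh3, DIAD, THF) should give the cis ester, (2S,3S,6S)-2-[4-(benzyloxy)benzyl]-6-[(tert-butyldimethylsilyl)oxy]-3,6-dihydro-2H-pyran-3-yl 4-nitrobenzoate F2. Methanolysis (K2CO3, MeOH) releases the cis allylic alcohol, (2S,3S,6S)-2-[4-(benzyloxy)benzyl]-6-[(tert-butyldimethylsilyl)oxy]-3,6-dihydro-2H-pyran-3-ol F3. Hydroxyl-directed epoxidation (mCPBA, NaHCO3, CH2Cl2, 0 °C), reinforced by the silyloxy group on the opposite face, should give the all-cis epoxy alcohol, 4-[4-(benzyloxy)benzyl]-2-[(tert-butyldimethylsilyl)oxy]-3,7-dioxabicyclo[4.1.0]heptan-5-ol with oxirane and hydroxyl cis to the side chain F4. LiAlH4 (THF, 0 °C) should then open the oxirane trans-diaxially at C4, the carbon remote from the acetal centre, to give 13.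

2. Step 12. Ring–chain opening of the lactol may be slow, and the basic benzylic ylide may enolise the α-benzyloxy aldehyde, eroding C3, or simply return the lactol. The fallback forms the C1=C2 bond by metathesis; it sets out from 15 and comes back at 19. Methylenation with the more reactive Ph3P=CH2 (Ph3PCH3Br, KHMDS, THF, 0 °C → rt), long established for O-benzylated sugar lactols, should give (3R,5S,6S)-3,5-bis(benzyloxy)-7-[4-(benzyloxy)phenyl]hept-1-en-6-ol F5. Olefin cross-metathesis with commercial 4-(benzyloxy)-3-methoxystyrene (Hoveyda–Grubbs II, CH2Cl2, 40 °C) should then give 19 as its E isomer.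

3. Step 13. Hydrogenolysis of the allylic C3–O bond may compete with saturation of the styrenyl alkene, losing the C3 oxygen, or debenzylation may stall. The fallback separates the two events; it sets out from 19 and comes back at 20. Metal-free diimide reduction (2-nitrobenzenesulfonyl hydrazide, Et3N, CH2Cl2, rt) should saturate the alkene to (3S,5S,6S)-3,5-bis(benzyloxy)-1-[4-(benzyloxy)-3-methoxyphenyl]-7-[4-(benzyloxy)phenyl]heptan-6-ol F6. Hydrogenolysis (H2, Pd(OH)2/C, EtOAc/MeOH, rt) then removes the four benzyl groups to give 20.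

**Further compounds**

F1 | step 8 | (2S,3R,6S)-2-[4-(benzyloxy)benzyl]-6-[(tert-butyldimethylsilyl)oxy]-3,6-dihydro-2H-pyran-3-ol | O[C@@H]1C=C[C@H](O[Si](C)(C)C(C)(C)C)O[C@H]1Cc1ccc(OCc2ccccc2)cc1
F2 | step 8 | (2S,3S,6S)-2-[4-(benzyloxy)benzyl]-6-[(tert-butyldimethylsilyl)oxy]-3,6-dihydro-2H-pyran-3-yl 4-nitrobenzoate | O=C(O[C@H]1C=C[C@H](O[Si](C)(C)C(C)(C)C)O[C@H]1Cc1ccc(OCc2ccccc2)cc1)c1ccc(cc1)[N+](=O)[O-]
F3 | step 8 | (2S,3S,6S)-2-[4-(benzyloxy)benzyl]-6-[(tert-butyldimethylsilyl)oxy]-3,6-dihydro-2H-pyran-3-ol | O[C@H]1C=C[C@H](O[Si](C)(C)C(C)(C)C)O[C@H]1Cc1ccc(OCc2ccccc2)cc1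
F4 | step 8 | 4-[4-(benzyloxy)benzyl]-2-[(tert-butyldimethylsilyl)oxy]-3,7-dioxabicyclo[4.1.0]heptan-5-ol, oxirane and hydroxyl cis to the side chain | O[C@H]1[C@H]2O[C@H]2[C@H](O[Si](C)(C)C(C)(C)C)O[C@H]1Cc1ccc(OCc2ccccc2)cc1
F5 | step 12 | (3R,5S,6S)-3,5-bis(benzyloxy)-7-[4-(benzyloxy)phenyl]hept-1-en-6-ol | C=C[C@H](OCc1ccccc1)C[C@H](OCc1ccccc1)[C@@H](O)Cc1ccc(OCc2ccccc2)cc1
F6 | step 13 | (3S,5S,6S)-3,5-bis(benzyloxy)-1-[4-(benzyloxy)-3-methoxyphenyl]-7-[4-(benzyloxy)phenyl]heptan-6-ol | COc1cc(CC[C@H](OCc2ccccc2)C[C@H](OCc2ccccc2)[C@@H](O)Cc2ccc(OCc3ccccc3)cc2)ccc1OCc1ccccc1
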